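Everything rests on cutting the C1–C6 bond of ring A (C1 butyryl-bearing, C2 C–OH, C3 CMe2, C4 C–OH, C5 bridge-bearing, C6 C=O) and leaving this ring open to the end. The precursor is a tert-butyl β-keto ester in which C1 is hidden as an sp carbon of a C2≡C1 ynone, so C5 is its only carbon nucleophile when the unprotected ring D–C–B trimer is attached. In one operation the ester oxygen adds to C2, isobutene leaves, and acyl carbon C6 migrates from that oxygen to C1. The step exploits the 1,3,5-oxygen pattern of ring A and its non-enolisable C3, which blocks aromatisation and rival closures.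

Key step: step 8

Remark on the chemistry: ring B is the phlorobutyrophenone ring joined to ring A, ring C the next one, and ring D the terminal C-methylated ring. Keto/enol tautomers of ring A and of all β-dicarbonyl units are treated as one compound. The target has no stereocentre.

Step 1
Reactants: 1 phloroglucinol (benzene-1,3,5-triol); 2 butanoyl chloride
Product: 3 1-(2,4,6-trihydroxyphenyl)butan-1-one (phlorobutyrophenone)
Conditions: AlCl3 (3.5 equiv), CH2Cl2/PhNO2, 0 → 40 °C; ice/HCl
Reagents that add atoms: none
Why: Friedel–Crafts C-acylation of the very electron-rich triol should stop at the monoketone because the first acyl group, chelated to aluminium, deactivates the ring.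

Step 2
Reactants: 4 2-methylphloroglucinol (2-methylbenzene-1,3,5-triol); 2 butanoyl chloride
Product: 5 1-(2,4,6-trihydroxy-3-methylphenyl)butan-1-one (methylphlorobutyrophenone, future ring D)
Conditions: AlCl3 (3.5 equiv), CH2Cl2/PhNO2, 0 → 40 °C; ice/HCl
Reagents that add atoms: none
Why: Friedel–Crafts acylation in which the two free ring positions of 4 are equivalent by symmetry, so a single monoketone should form.

Step 3
Reactants: 5 methylphlorobutyrophenone; 3 phlorobutyrophenone
Product: 8 1-[3-[(3-butanoyl-2,4,6-trihydroxyphenyl)methyl]-2,4,6-trihydroxy-5-methylphenyl]butan-1-one (ring D–C dimer), via Mannich base 6 (not isolated), via ortho-quinone methide 7 (not isolated)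
Conditions: [Me2N=CH2]I (1.0 equiv), NaOAc (1.1 equiv), MeCN, rt; then 3 (4 equiv), 65 °C
Reagents that add atoms: N,N-dimethylmethyleneiminium iodide, C=[N+](C)C.[I-]
Why: Mannich aminomethylation at the only free ring carbon of 5, then thermal loss of dimethylamine, gives an ortho-quinone methide that a free ring carbon of 3 takes up in a Michael-type Friedel–Crafts alkylation, the excess of 3 limiting double capping.

Step 4
Reactants: 8 ring D–C dimer; 3 phlorobutyrophenone
Product: 11 ring D–C–B trimer (8 carrying at the free carbon of ring C a CH2 joined to C3 of a further 1-butanoyl-2,4,6-trihydroxyphenyl ring), via Mannich base 9 (not isolated), via ortho-quinone methide 10 (not isolated)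
Conditions: [Me2N=CH2]I (1.0 equiv), NaOAc (1.1 equiv), THF/MeCN, rt; then 3 (4 equiv), 65 °C
Reagents that add atoms: N,N-dimethylmethyleneiminium iodide, C=[N+](C)C.[I-]
Why: The same Mannich / ortho-quinone methide Michael sequence as in step 3, in which 8 offers a single free ring carbon (on ring C) for aminomethylation and the excess of symmetric 3 should keep the new ring B monosubstituted.

Step 5
Reactants: 12 2,2-dimethylbut-3-ynoic acid; 13 mono-tert-butyl malonate
Product: 16 tert-butyl 4,4-dimethyl-3-oxohex-5-ynoate, via acyl imidazolide 14 (not isolated), via magnesium enolate 15 (not isolated)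
Conditions: 12, 1,1'-carbonyldiimidazole, THF, rt; separately 13, iPrMgCl (2 equiv), THF, 0 °C → rt; combine, 40 °C; 1 M HCl
Reagents that add atoms: none
Why: Decarboxylative Claisen condensation of a malonate half-ester magnesium enolate with an acyl imidazolide, which is mild enough for the terminal alkyne and workable at the quaternary α-carbon.

Step 6
Reactants: 16 tert-butyl 4,4-dimethyl-3-oxohex-5-ynoate; 17 N-methoxy-N-methylbutanamide
Product: 19 tert-butyl 4,4-dimethyl-3,7-dioxodec-5-ynoate, via dilithio dianion 18 (not isolated)
Conditions: LiN(iPr)2 (2.2 equiv), THF, −78 °C; then 17, −78 → −20 °C; inverse quench into cold 1 M HCl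
Reagents that add atoms: none
Why: Weinreb ketone synthesis in which the first equivalent of base stores the β-keto ester as its unreactive enolate (the quaternary carbon leaves no γ-hydrogen) and the second forms the acetylide, which alone is acylated, the chelated tetrahedral adduct preventing over-addition.

Step 7
Reactants: 11 ring D–C–B trimer; 19 tert-butyl 4,4-dimethyl-3,7-dioxodec-5-ynoate
Product: 22 tert-butyl 4,4-dimethyl-3,7-dioxo-2-[(ring B of the D–C–B trimer)methyl]dec-5-ynoate (racemic open-chain precursor of ring A), via Mannich base 20 (not isolated), via ortho-quinone methide 21 (not isolated)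
Conditions: [Me2N=CH2]I (1.0 equiv), NaOAc (1.1 equiv), THF/MeCN, rt; then 19 (3 equiv), AcOH (5 equiv), 60 °C; dilute HCl wash
Reagents that add atoms: N,N-dimethylmethyleneiminium iodide, C=[N+](C)C.[I-]
Why: Mannich reaction followed by Michael addition to an ortho-quinone methide, in which 11 has one free ring carbon (ring B) and in 19 the CH2 between ketone and ester (future C5) is the only acidic C–H because future C1 is an sp carbon, so the bridge can form only at C5, the new stereocentre arising racemic and being erased in step 8.

Step 8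
Reactants: 22 open-chain precursor
Product: 25 target CNP0246352.0, via enol lactone 23 (not isolated), via acylketene 24 (not isolated)
Conditions: Ph3PAuNTf2 (5 mol %), dry CH2Cl2/AcOH 4:1, rt; evaporate; then Et3N (12 equiv), DMAP (0.2 equiv), dry MeCN, 4 Å MS, 45 °C; cold 1 M HCl
Reagents that add atoms: none
Why: Monovalent gold activates the C2≡C1 triple bond and the carbonyl oxygen of the tert-butyl ester attacks C2, the β-carbon of the ynone, in a 6-exo-dig closure helped by the gem-dialkyl effect of C3; loss of isobutene and protodeauration give the temporary (Z)-enol lactone 23 without ever freeing a decarboxylation-prone β-keto acid. With Et3N the acidic C5–H of 23 is removed and the enolate opens by E1cB expulsion of the β-diketone enolate to acylketene 24 (DMAP can carry the same acyl group), in which C1, now the central carbon of a β-diketone, attacks ketene carbon C6 in a 6-(enolendo)-exo-dig closure that makes the C1–C6 bond and ring A. The closest known reaction types are the gold-catalysed cyclisation of tert-butyl β-keto alkynoates to 4-hydroxy-2-pyrones with loss of isobutene, the base- or DMAP-mediated O-to-C acyl migration of enol esters and ylidene lactones to 2-acyl-1,3-diones, and the Claisen cyclisation of 3,5,7-triketo esters to acylphloroglucinols. No stereocentre is created, and the labile centre C5 of 22 becomes sp2. The step needs C- over O-acylation, and the substrate secures it because every O-acylation (return to 23 or capture by a neighbouring phenol of ring B) gives a β-keto ester of a good leaving group that reverts to 24, whereas C-acylation gives the doubly hydrogen-bonded, strongly acidic ring A as its anion and is irreversible. Aldol closure of C5 onto the butyryl carbonyl is disfavoured because C5 is fully substituted, and the quaternary C3 excludes aromatisation and leaves only four-membered alternatives for attack at C2.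

Compound list
1 | phloroglucinol | Oc1cc(O)cc(O)c1 | starting material
2 | butanoyl chloride | CCCC(=O)Cl | starting material
3 | 1-(2,4,6-trihydroxyphenyl)butan-1-one (phlorobutyrophenone) | CCCC(=O)c1c(O)cc(O)cc1O | intermediate
4 | 2-methylphloroglucinol | Cc1c(O)cc(O)cc1O | starting material
5 | 1-(2,4,6-trihydroxy-3-methylphenyl)butan-1-one | CCCC(=O)c1c(O)cc(O)c(C)c1O | intermediate
6 | 1-[3-[(dimethylamino)methyl]-2,4,6-trihydroxy-5-methylphenyl]butan-1-one (Mannich base of 5) | CCCC(=O)c1c(O)c(CN(C)C)c(O)c(C)c1O | intermediate
7 | 4-butanoyl-3,5-dihydroxy-2-methyl-6-methylidenecyclohexa-2,4-dien-1-one (ortho-quinone methide from 6) | C=C1C(=O)C(C)=C(O)C(C(=O)CCC)=C1O | intermediate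
8 | ring D–C dimer, 1-[3-[(3-butanoyl-2,4,6-trihydroxyphenyl)methyl]-2,4,6-trihydroxy-5-methylphenyl]butan-1-one | CCCC(=O)c1c(O)c(C)c(O)c(Cc2c(O)cc(O)c(C(=O)CCC)c2O)c1O | intermediate
9 | Mannich base of 8 (CH2NMe2 at the free carbon of ring C) | CCCC(=O)c1c(O)c(C)c(O)c(Cc2c(O)c(CN(C)C)c(O)c(C(=O)CCC)c2O)c1O | intermediate
10 | ortho-quinone methide from 9 (ring C as 6-methylidenecyclohexa-2,4-dienone) | C=C1C(=O)C(Cc2c(O)c(C)c(O)c(C(=O)CCC)c2O)=C(O)C(C(=O)CCC)=C1O | intermediate
11 | ring D–C–B trimer (one free ring carbon, on ring B) | CCCC(=O)c1c(O)c(C)c(O)c(Cc2c(O)c(Cc3c(O)cc(O)c(C(=O)CCC)c3O)c(O)c(C(=O)CCC)c2O)c1O | intermediate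
12 | 2,2-dimethylbut-3-ynoic acid | C#CC(C)(C)C(=O)O | starting material
13 | mono-tert-butyl malonate | CC(C)(C)OC(=O)CC(=O)O | starting material
14 | 1-(2,2-dimethylbut-3-ynoyl)imidazole | C#CC(C)(C)C(=O)n1ccnc1 | intermediate
15 | bis(chloromagnesium) enolate-carboxylate of 13 | CC(C)(C)O/C([O-])=C/C(=O)[O-].[Mg+2].[Mg+2].[Cl-].[Cl-] | intermediate
16 | tert-butyl 4,4-dimethyl-3-oxohex-5-ynoate | C#CC(C)(C)C(=O)CC(=O)OC(C)(C)C | intermediate
17 | N-methoxy-N-methylbutanamide | CCCC(=O)N(C)OC | starting material
18 | dilithio dianion of 16 (enolate and acetylide) | [Li+].[Li+].[C-]#CC(C)(C)/C([O-])=C/C(=O)OC(C)(C)C | intermediate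
19 | tert-butyl 4,4-dimethyl-3,7-dioxodec-5-ynoate | CCCC(=O)C#CC(C)(C)C(=O)CC(=O)OC(C)(C)C | intermediate
20 | Mannich base of 11 (CH2NMe2 at the free carbon of ring B) | CCCC(=O)c1c(O)c(C)c(O)c(Cc2c(O)c(Cc3c(O)c(CN(C)C)c(O)c(C(=O)CCC)c3O)c(O)c(C(=O)CCC)c2O)c1O | intermediate
21 | ortho-quinone methide from 20 (ring B as 6-methylidenecyclohexa-2,4-dienone) | C=C1C(=O)C(Cc2c(O)c(Cc3c(O)c(C)c(O)c(C(=O)CCC)c3O)c(O)c(C(=O)CCC)c2O)=C(O)C(C(=O)CCC)=C1O | intermediate
22 | open-chain precursor, tert-butyl 4,4-dimethyl-3,7-dioxo-2-[(ring B of the trimer)methyl]dec-5-ynoate, racemic | CCCC(=O)C#CC(C)(C)C(=O)C(Cc1c(O)c(Cc2c(O)c(Cc3c(O)c(C)c(O)c(C(=O)CCC)c3O)c(O)c(C(=O)CCC)c2O)c(O)c(C(=O)CCC)c1O)C(=O)OC(C)(C)C | intermediate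
23 | enol lactone, (6Z)-4-hydroxy-5,5-dimethyl-6-(2-oxopentylidene)-3-[(ring B of the trimer)methyl]-5,6-dihydro-2H-pyran-2-one | CCCC(=O)/C=C1\OC(=O)C(Cc2c(O)c(Cc3c(O)c(Cc4c(O)c(C)c(O)c(C(=O)CCC)c4O)c(O)c(C(=O)CCC)c3O)c(O)c(C(=O)CCC)c2O)=C(O)C1(C)C | intermediate
24 | acylketene, 4,4-dimethyl-3,5,7-trioxo-2-[(ring B of the trimer)methyl]dec-1-en-1-one | CCCC(=O)CC(=O)C(C)(C)C(=O)C(=C=O)Cc1c(O)c(Cc2c(O)c(Cc3c(O)c(C)c(O)c(C(=O)CCC)c3O)c(O)c(C(=O)CCC)c2O)c(O)c(C(=O)CCC)c1O | intermediate
25 | CNP0246352.0 (ring A–B–C–D tetramer) | CCCC(=O)C1=C(O)C(C)(C)C(O)=C(Cc2c(O)c(Cc3c(O)c(Cc4c(O)c(C)c(O)c(C(=O)CCC)c4O)c(O)c(C(=O)CCC)c3O)c(O)c(C(=O)CCC)c2O)C1=O | target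

Total step count: 8. Longest linear sequence: 5 steps (2, 3, 4, 7, 8).

Steps most likely to fail

First, step 8.
- Gold activation of the electron-poor, neopentyl-type alkyne may be sluggish.
- Adventitious water may hydrate the triple bond.
- The O-to-C migration may be slow because the lactone rests as its unreactive enolate.
- Warm amine base may exchange the methylene bridges by retro-Michael cleavage.

The fallback closes ring A before the union instead of after it. It sets out from 19, which with the same gold catalyst should give the small enol lactone (6Z)-4-hydroxy-5,5-dimethyl-6-(2-oxopentylidene)-5,6-dihydro-2H-pyran-2-one F1. This fragment holds no phenol and no bridge, so NaOMe in refluxing MeOH can drive the Claisen-type recyclisation to butyrylfilicinic acid (2-butanoyl-3,5-dihydroxy-4,4-dimethylcyclohexa-2,5-dien-1-one) F2. F2 is a strong carbon acid with one free ring carbon. It replaces 19 in the second stage of step 7, takes up ortho-quinone methide 21 generated from 20, and comes back to the route at 25.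

Second, step 7.
- The weakly acidic β-keto ester may react too slowly, so the quinone methide is lost to self-reaction or bridge exchange.
- A second alkylation may occur at C5.
- Released amine may add in a conjugate fashion to the ynone.
- A ring B phenol may cyclodehydrate onto the C4 ketone.

The fallback inverts the polarity of the union. It sets out from 19, whose only active methylene should be aminomethylated by [Me2N=CH2]I and NaOAc to tert-butyl 2-[(dimethylamino)methyl]-4,4-dimethyl-3,7-dioxodec-5-ynoate F3. Gentle warming removes dimethylamine and gives tert-butyl 4,4-dimethyl-2-methylidene-3,7-dioxodec-5-ynoate F4. The free ring B carbon of 11 (NaOAc/AcOH buffer) intercepts this strong Michael acceptor in a Friedel–Crafts-type conjugate addition, which comes back to the route at 22.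

Third, step 4.
- Compound 3 may be capped twice.
- The existing D–C bridge may cleave and re-form while a quinone methide is generated from a compound that already holds a bridge, which would scramble the chain length.

The fallback builds the central bridge first. It sets out from 3, which in excess is condensed with aqueous formaldehyde (dilute KOH, rt, short contact) to the symmetric 3,3'-methylenebis(2,4,6-trihydroxybutyrophenone) F5. F5 in excess is then alkylated by ortho-quinone methide 7 generated from the monomeric Mannich base 6. The electrophile therefore never comes from a bridged compound, and the sequence comes back to the route at 11.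

Further compounds
F1 | step 8 | (6Z)-4-hydroxy-5,5-dimethyl-6-(2-oxopentylidene)-5,6-dihydro-2H-pyran-2-one | CCCC(=O)/C=C1\OC(=O)C=C(O)C1(C)C
F2 | step 8 | butyrylfilicinic acid (2-butanoyl-3,5-dihydroxy-4,4-dimethylcyclohexa-2,5-dien-1-one) | CCCC(=O)C1=C(O)C(C)(C)C(O)=CC1=O
F3 | step 7 | tert-butyl 2-[(dimethylamino)methyl]-4,4-dimethyl-3,7-dioxodec-5-ynoate (racemic) | CCCC(=O)C#CC(C)(C)C(=O)C(CN(C)C)C(=O)OC(C)(C)C
F4 | step 7 | tert-butyl 4,4-dimethyl-2-methylidene-3,7-dioxodec-5-ynoate | CCCC(=O)C#CC(C)(C)C(=O)C(=C)C(=O)OC(C)(C)C
F5 | step 4 | 3,3'-methylenebis(2,4,6-trihydroxybutyrophenone) | CCCC(=O)c1c(O)cc(O)c(Cc2c(O)cc(O)c(C(=O)CCC)c2O)c1O
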